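## The problem

The target is a 2-arylbenzofuran in which ring A (the benzo ring, C3a–C7a) carries hydroxyl groups at C4 and C6, hydrogen at C5 and a (2R)-3-methylbut-3-en-2-yl group at C7. Ring C, attached at C2, is a resorcinol whose two positions flanking the C2–C1' bond (C2' and C6') both carry prenyl groups, so this bond is doubly ortho-substituted and hindered. The only stereocentre is the benzylic, allylic carbon of the C7 side chain; nothing else in the molecule can relay chirality to it, so a reagent must set it, and strong base (deprotonation, migration of the isopropenyl double bond into conjugation) must then be kept from it. Acid is the general enemy: each prenyl group lies ortho to a phenol (chroman formation), the isopropenyl group lies ortho to the C6 hydroxyl (dihydrobenzofuran formation), and ring A is an easily oxidised phloroglucinol-type arene, so the last deprotection must be fluoride-based and hydrogenation is excluded. Two regiochemical questions remain: ring A is substituted at every carbon, and ring C must be prenylated at C2' and C6' and not at C4', the site between the hydroxyls that electrophiles prefer. The feature that opens the key step is the sequence on ring A read from C3a: C4 (oxygen), C5 (hydrogen), C6 (oxygen), C7 (carbon substituent), C7a (ring oxygen). A ketene carbonyl (C4), the CH of a terminal ynol ether (C5), its oxygen-bearing carbon (C6) and a ketene α-carbon (C7) deliver exactly this pattern onto the C2=C3 bond of a 2-furyl group (C7a, C3a), and furyl C3 is the only carbon at which such a ring can close.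

## Retrosynthesis

**Target 31 to bis-silyl ether 30.** Only the two O–Si bonds on ring A are cut. Silyl ethers are chosen over acetal or alkyl ethers because fluoride removes them without acid. The forward step must leave three acid-prone alkenes and four phenols untouched.

**Ring C: 30 to triketone 28, then to ester 20 and diketone 26.** The C1'–C6' bond is cut as an aldol condensation and the C1'–C2' bond as a Claisen acylation, so ring C arises from one ester carbon and the five-carbon chain C5–C9 of symmetrical diketone 26. The neighbouring cut, a cross-coupling at C2–C1', would need a separately made, doubly ortho-substituted ring C halide and a hindered biaryl coupling. The acyclic route carries both prenyl groups in 26 from the outset, so the C2'/C6' versus C4' question never arises. The precursors are a benzofuran ester and a C15 diketone. The forward reactions must acylate a secondary carbanion and then close a six-membered ring onto an aryl ketone without base-induced damage at the side chain.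

**Ester 20 to phenol 19.** One O–Si bond is cut; the C4 hydroxyl needs cover for the carbanion chemistry and gets the same bulky silyl group that C6 already carries.

**Ring A: 19 to acid chloride 7 and siloxyalkyne 14 (key disconnection).** The bonds C4–C5, C6–C7 and C3a–C4 are cut, taking the benzofuran back to a furan with an acyl chloride side chain and a two-carbon ynol ether. Stepwise substitution of a preformed benzofuran or phloroglucinol would face four regiochemical decisions on ring A; here each substituent has its place fixed by the polarity of the two partners. The precursor is much simpler: one ring fewer, and the stereocentre sits on an acyclic chain. The forward reaction must build a fully substituted ketene carbon into the ring and must not disturb the adjacent stereocentre.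

**Acid chloride 7 to acid 6, ester 3, and then chloride 1 and alcohol 2.** The C2–C3 bond of the pentenoic acid is cut as an ester-enolate Claisen rearrangement of the (E)-2-methylbut-2-enyl ester 3, which creates the stereocentre and the isopropenyl group together. An enolate alkylation with a secondary allylic electrophile would give mixtures of direct and transposed substitution. Ester 3 is reached by carbonylative union of 1 and 2. The rearrangement must be enantioselective at C3; C2 is irrelevant because it becomes the ketene carbon.

**Siloxyalkyne 14 to bromovinyl ether 12, vinyl ether 10 and tetrahydrofuran 8.** The triple bond is made by elimination from a 2-bromovinyl silyl ether, itself from the silyl vinyl ether. This order puts silicon on oxygen before the alkyne exists, so the carbon-versus-oxygen silylation question of an unsubstituted ynolate is avoided.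

**Diketone 26 to monoprenyl diketone 24, and then to pentane-2,4-dione 21 and prenyl bromide 22.** The two terminal C–C bonds are cut one at a time as dianion alkylations. Each alkylation uses one equivalent of 22 and is carried out as a step of its own, so that the second dianion is formed from purified 24 and the bromide enters only at the remaining methyl terminus.

## Roads not taken

**Alternative 1: ketone annulation across a ring A ortho-dihalide.**
- Cut and forward step: the furan ring is cut at C3–C3a and O1–C7a. Under palladium catalysis the enolate of the ring C methyl ketone A3 is arylated at the iodide of the ring A dihalide A2, and the enolate oxygen then displaces the neighbouring bromide, giving the tetrakis(methoxymethyl) ether A1.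
- Merits: it is more convergent than the chosen plan, joining two finished halves in the ring-forming step, and it needs no late construction of ring C.
- Weak points: A2 is a hexasubstituted benzene whose adjacent bromide and iodide must be placed between an acetal ether and the stereogenic side chain, and that side chain must be attached enantioselectively to an arene. The C–O closure takes place at a bromide flanked by the branched alkyl group. The four acetal ethers of A1 can only be removed with acid, which the prenyl and isopropenyl groups next to free phenols do not tolerate.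
- Comparison: the chosen plan is less convergent, but it fixes all of ring A in one regiospecific step, creates the stereocentre on an acyclic ester, and ends with fluoride.

**Alternative 2: twofold aromatic Claisen rearrangement for the ring C prenyl groups.**
- Cut and forward step: the two aryl–CH2 bonds of ring C are cut. Heating the bis(1,1-dimethylallyl) ether A5 moves each allyl group with inversion to the adjacent free carbon, while a bromine at C4' blocks the other ortho site, giving A4.
- Merits: it settles the C2'/C6' regiochemistry as cleanly as the chosen plan and avoids polyanion chemistry.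
- Weak points: it is a tactic for ring C only, and the benzofuran core with its stereocentre must still come from elsewhere. The tertiary allyl ethers next to bromine are hard to make without a partial hydrogenation that the isopropenyl group would have to survive. The migration ends at carbons next to the biaryl bond, and the blocking bromine must later be removed reductively in the presence of three alkenes.
- Comparison: for ring C alone it is about as good; the chosen plan avoids the extra halogen and ether steps by carrying the prenyl groups in an acyclic diketone, but pays with a demanding aldol closure.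

**Alternative 3: acylation and intramolecular Wittig closure of ring B.**
- Cut and forward step: the furan is cut at O1–C2 and C2=C3. The phenolic phosphonium salt A7 is O-acylated by the ring C acid chloride A8, and the ylide attacks the new ester carbonyl, giving the tetrakis(silyl) ether A6.
- Merits: this is the best-precedented way to a 2-arylbenzofuran, it is convergent, and its final deprotection is the same fluoride step as in the chosen plan.
- Weak points: the ester carbonyl that the ylide must attack is flanked by two ortho prenyl groups, so olefination is slow and ester cleavage competes. A7 needs a pentasubstituted phenol with a benzylic phosphonium group and the stereocentre already on the arene, which again raises the ring A regiochemistry and the enantioselective aryl–alkyl bond.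
- Comparison: the chosen plan also has a hindered carbonyl addition (the aldol closing ring C), but there the nucleophile is tethered and aromatisation makes the step irreversible; its real advantage is that ring A and the stereocentre are solved together.

Key step: step 7

Assumption: the (4S,5S)-bromoborane controller is taken to deliver the (3S) acid 6; the sense is checked on the first run, and the (4R,5R) reagent, made the same way from the enantiomeric diamine, is used if the opposite acid is found.

Remark: acid 6 and acid chloride 7 are drawn without configuration at C2, because either epimer gives the same ketene 15. The descriptor of the side-chain centre changes from S (6, 7) to R (15 onward) only through a change in ligand priority; the spatial arrangement is the same throughout. "Furan C3" means the ring carbon next to the one that bears the side chain (C4 in the numbering of the furan-2-carboxylate names); it becomes C3a of the benzofuran.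

## Route

Step 1
Reactants: 1 methyl 5-(chloromethyl)furan-2-carboxylate; 2 (2E)-2-methylbut-2-en-1-ol
Product: 3 methyl 5-(2-{[(2E)-2-methylbut-2-en-1-yl]oxy}-2-oxoethyl)furan-2-carboxylate
Conditions: PdCl2(PPh3)2 (cat.), CO (1 atm), i-Pr2NEt, THF, 50 °C
Reagents that add atoms: carbon monoxide, [C-]#[O+]
Why: Palladium-catalysed alkoxycarbonylation of a benzylic-type chloride: oxidative addition of the furfuryl C–Cl bond to zerovalent palladium, CO insertion and alcoholysis of the acylpalladium by the allylic alcohol. The activated chloride should be consumed much faster than the allylic ester product can ionise on CO-ligated palladium, and the hindered amine does not alkylate.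

Step 2
Reactants: 3 methyl 5-(2-{[(2E)-2-methylbut-2-en-1-yl]oxy}-2-oxoethyl)furan-2-carboxylate
Product: 6 (3S)-2-[5-(methoxycarbonyl)furan-2-yl]-3,4-dimethylpent-4-enoic acid (C2 epimers), via boron ketene acetal 4 (not isolated), via acyloxyborane 5 (not isolated)
Conditions: (4S,5S)-2-bromo-1,3-bis{[3,5-bis(trifluoromethyl)phenyl]sulfonyl}-4,5-diphenyl-1,3,2-diazaborolidine (2.2 equiv, from the bis-sulfonamide and BBr3, CH2Cl2), i-Pr2NEt, CH2Cl2, −78 → −20 °C, then rt; aqueous work-up
Reagents that add atoms: none
Why: Enantioselective Ireland–Claisen rearrangement: soft enolisation by the chiral bromoborane and amine gives a boron ketene acetal of one geometry, which rearranges through a chair transition state whose two mirror-image forms are told apart by the C2-symmetric sulfonamide ligand, so the methyl-bearing carbon C3 is set by reagent control. C2 is set as well but does not matter, since it becomes the ketene carbon in step 7; excess controller allows for the second ester carbonyl.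

Step 3
Reactants: 6 (3S)-2-[5-(methoxycarbonyl)furan-2-yl]-3,4-dimethylpent-4-enoic acid
Product: 7 methyl 5-[(3S)-1-chloro-3,4-dimethyl-1-oxopent-4-en-2-yl]furan-2-carboxylate (C2 epimers)
Conditions: 1-chloro-N,N,2-trimethylprop-1-en-1-amine, CH2Cl2, 0 °C → rt; volatiles removed, used crude
Reagents that add atoms: 1-chloro-N,N,2-trimethylprop-1-en-1-amine, CC(C)=C(Cl)N(C)C
Why: Neutral chlorination of a carboxylic acid with an α-chloroenamine; no HCl is released, so the furan and the isopropenyl group see no acid, and the amide co-product is inert in step 7.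

Step 4
Reactants: 8 oxolane (tetrahydrofuran)
Product: 10 (ethenyloxy)tri(propan-2-yl)silane, via lithium ethenolate 9 (not isolated)
Conditions: n-BuLi, THF, rt, 16 h; then i-Pr3SiCl, DMPU, −78 °C → rt
Reagents that add atoms: chlorotri(propan-2-yl)silane, CC(C)[Si](Cl)(C(C)C)C(C)C
Why: Deprotonation of tetrahydrofuran next to oxygen is followed by [3+2] cycloreversion to ethene and the lithium enolate of acetaldehyde, which the bulky silyl chloride captures on oxygen; this is the standard route to silyl vinyl ethers.

Step 5
Reactants: 10 (ethenyloxy)tri(propan-2-yl)silane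
Product: 12 {[(Z)-2-bromoethenyl]oxy}tri(propan-2-yl)silane, via dibromide 11 (not isolated)
Conditions: Br2, CH2Cl2, −78 °C; then Et3N, −78 °C → rt
Reagents that add atoms: bromine, BrBr
Why: Bromine addition to an enol ether followed by amine-induced loss of HBr from the α-bromo ether is the classical route to 2-halovinyl ethers; the bulky silyl group should resist attack of bromide at silicon. Any E isomer formed is carried along, since both isomers converge in step 6.

Step 6
Reactants: 12 {[(Z)-2-bromoethenyl]oxy}tri(propan-2-yl)silane
Product: 14 (ethynyloxy)tri(propan-2-yl)silane, via lithium siloxyacetylide 13 (not isolated)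
Conditions: LiN(i-Pr)2 (2.2 equiv), THF, −78 → −20 °C; then H2O (pH 7 buffer), −78 °C
Reagents that add atoms: none
Why: β-Elimination of HBr from a 2-bromovinyl ether with an amide base is the standard preparation of ynol ethers. The second equivalent of base holds the product as its acetylide until the cold neutral quench, and the hindered silyl group should suppress migration from oxygen to carbon.

Step 7
Reactants: 7 methyl 5-[(3S)-1-chloro-3,4-dimethyl-1-oxopent-4-en-2-yl]furan-2-carboxylate; 14 (ethynyloxy)tri(propan-2-yl)silane
Product: 19 methyl 4-hydroxy-7-[(2R)-3-methylbut-3-en-2-yl]-6-{[tri(propan-2-yl)silyl]oxy}-1-benzofuran-2-carboxylate, via furylketene 15 (not isolated), via cyclobutenone 16 (not isolated), via dienylketene 17 (not isolated), via cyclohexadienone 18 (not isolated)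
Conditions: Et3N, toluene, 0 °C → rt; filtration under Ar; then 14 (1.2 equiv), toluene, 80 → 110 °C
Reagents that add atoms: none
Why: Et3N dehydrochlorinates 7 to furyl(alkyl)ketene 15, erasing C2; after removal of the ammonium salt the nucleophilic CH terminus of 14 attacks the ketene carbonyl carbon and the silyloxy-stabilised cation closes on the ketene α-carbon, giving the 3-siloxy-4,4-disubstituted cyclobutenone 16 (bonds C4–C5 and C6–C7). On heating, 16 opens by conrotatory four-electron electrocyclic cleavage to dienylketene 17, whose ketene carbon closes on furan C3 by a thermal six-electron electrocyclisation that forms C3a–C4 and ring A, and tautomerisation of cyclohexadienone 18 gives phenol 19. The closest known reaction type is the Danheiser benzannulation in its aryl- and heteroarylketene form, together with the conversion of diaryl- and aryl(alkyl)ketenes plus alkoxyalkynes into 4-arylcyclobutenones and then naphthols. No stereocentre is created: the sp3 centres at cyclobutenone C4 and at C3a are transient, and the side-chain centre lies outside the reacting π system. Regioselectivity of the [2+2] stage comes from the polarisation of the ynol ether, which puts the silyloxy carbon next to C7 and hydrogen at C5; site selectivity of the closure comes from the furan, whose C3 is the only carbon next to the ketene-bearing position. Only the dienylketene isomer with the furyl group cis to the ketene can cyclise; the other recloses to 16, so the reversible ring opening should funnel material to 19. The ester on the furan makes the α-hydrogen of 7 more acidic and the ketene more electrophilic, and tempers the furan as a diene.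

Step 8
Reactants: 19 methyl 4-hydroxy-7-[(2R)-3-methylbut-3-en-2-yl]-6-{[tri(propan-2-yl)silyl]oxy}-1-benzofuran-2-carboxylate
Product: 20 methyl 7-[(2R)-3-methylbut-3-en-2-yl]-4,6-bis{[tri(propan-2-yl)silyl]oxy}-1-benzofuran-2-carboxylate
Conditions: i-Pr3SiCl, imidazole, DMF, rt
Reagents that add atoms: chlorotri(propan-2-yl)silane, CC(C)[Si](Cl)(C(C)C)C(C)C
Why: Silylation of a phenol with silyl chloride and imidazole; the C4 hydroxyl is the only acidic site, and the bulky silyl ether is chosen to withstand the carbanion chemistry of step 11.

Step 9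
Reactants: 21 pentane-2,4-dione; 22 1-bromo-3-methylbut-2-ene
Product: 24 7-methyloct-6-ene-2,4-dione, via acetylacetone dianion 23 (not isolated)
Conditions: LiN(i-Pr)2 (2.1 equiv), THF, 0 °C; then 22 (1.0 equiv), −78 → 0 °C; cold dil. aq. HCl
Reagents that add atoms: none
Why: Terminal alkylation of a β-diketone dianion (Hauser-type γ-alkylation): the terminal carbanion is the more basic and nucleophilic site and is alkylated by one equivalent of the primary allylic bromide, while the stabilised central enolate is left untouched.

Step 10
Reactants: 24 7-methyloct-6-ene-2,4-dione; 22 1-bromo-3-methylbut-2-ene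
Product: 26 2,12-dimethyltrideca-2,11-diene-6,8-dione, via monoprenyl diketone dianion 25 (not isolated)
Conditions: LiN(i-Pr)2 (2.1 equiv), THF, 0 °C; then 22 (1.05 equiv), −78 → 0 °C; cold dil. aq. HCl
Reagents that add atoms: none
Why: Second terminal alkylation by the same dianion chemistry: the second deprotonation of an unsymmetrical β-diketone occurs at the methyl terminus in preference to the substituted methylene, so the second prenyl group enters at the other end and the symmetrical diketone results.

Step 11
Reactants: 20 methyl 7-[(2R)-3-methylbut-3-en-2-yl]-4,6-bis{[tri(propan-2-yl)silyl]oxy}-1-benzofuran-2-carboxylate; 26 2,12-dimethyltrideca-2,11-diene-6,8-dione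
Product: 28 9-methyl-2-(3-methylbut-2-en-1-yl)-1-{7-[(2R)-3-methylbut-3-en-2-yl]-4,6-bis{[tri(propan-2-yl)silyl]oxy}-1-benzofuran-2-yl}dec-8-ene-1,3,5-trione (C2 epimers and enol forms), via diprenyl diketone dianion 27 (not isolated)
Conditions: 26 (3 equiv), LiN(i-Pr)2 (6 equiv), THF, 0 °C; then 20, −78 → 0 °C; AcOH quench
Reagents that add atoms: none
Why: Claisen-type acylation of a β-diketone dianion at its terminal carbanion by a non-enolisable aromatic ester. The excess dianion absorbs the acidic protons of the triketone formed, so no free amide base remains to touch the benzylic, allylic C–H.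

Step 12
Reactants: 28 9-methyl-2-(3-methylbut-2-en-1-yl)-1-{7-[(2R)-3-methylbut-3-en-2-yl]-4,6-bis{[tri(propan-2-yl)silyl]oxy}-1-benzofuran-2-yl}dec-8-ene-1,3,5-trione
Product: 30 5-{7-[(2R)-3-methylbut-3-en-2-yl]-4,6-bis{[tri(propan-2-yl)silyl]oxy}-1-benzofuran-2-yl}-4,6-bis(3-methylbut-2-en-1-yl)benzene-1,3-diol, via cyclic aldol 29 (not isolated)
Conditions: KOt-Bu, t-BuOH/THF, rt (≤40 °C); AcOH quench
Reagents that add atoms: none
Why: Intramolecular aldol condensation and aromatisation of a 1,3,5-triketone (polyketide-type resorcinol synthesis): C6 of the chain is the only carbon that can reach a carbonyl through a six-membered ring, and loss of water with enolisation of the two remaining ketones makes the closure irreversible. The hindered alkoxide in its own alcohol allows proton shuttling while sparing the bulky aryl silyl ethers; any partial loss of silyl groups is harmless because step 13 removes them.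

Step 13
Reactants: 30 5-{7-[(2R)-3-methylbut-3-en-2-yl]-4,6-bis{[tri(propan-2-yl)silyl]oxy}-1-benzofuran-2-yl}-4,6-bis(3-methylbut-2-en-1-yl)benzene-1,3-diol
Product: 31 2-[3,5-dihydroxy-2,6-bis(3-methylbut-2-en-1-yl)phenyl]-7-[(2R)-3-methylbut-3-en-2-yl]-1-benzofuran-4,6-diol
Conditions: Bu4NF, AcOH, THF, 0 °C → rt (degassed)
Reagents that add atoms: none
Why: Fluoride cleavage of aryl silyl ethers buffered with AcOH: the medium is not acidic enough to cyclise the prenyl or isopropenyl groups onto the neighbouring phenols and not basic enough to move the isopropenyl double bond.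

## Compound list

1 | methyl 5-(chloromethyl)furan-2-carboxylate | COC(=O)c1ccc(CCl)o1 | starting material
2 | (2E)-2-methylbut-2-en-1-ol | C/C=C(\C)CO | starting material
3 | methyl 5-(2-{[(2E)-2-methylbut-2-en-1-yl]oxy}-2-oxoethyl)furan-2-carboxylate | C/C=C(\C)COC(=O)Cc1ccc(C(=O)OC)o1 | intermediate
4 | methyl 5-[2-({(4S,5S)-1,3-bis{[3,5-bis(trifluoromethyl)phenyl]sulfonyl}-4,5-diphenyl-1,3,2-diazaborolidin-2-yl}oxy)-2-{[(2E)-2-methylbut-2-en-1-yl]oxy}ethenyl]furan-2-carboxylate (boron ketene acetal) | C/C=C(\C)COC(=Cc1ccc(C(=O)OC)o1)OB2N(S(=O)(=O)c3cc(C(F)(F)F)cc(C(F)(F)F)c3)[C@@H](c3ccccc3)[C@H](c3ccccc3)N2S(=O)(=O)c2cc(C(F)(F)F)cc(C(F)(F)F)c2 | intermediate (not isolated)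
5 | (4S,5S)-1,3-bis{[3,5-bis(trifluoromethyl)phenyl]sulfonyl}-4,5-diphenyl-1,3,2-diazaborolidin-2-yl (3S)-2-[5-(methoxycarbonyl)furan-2-yl]-3,4-dimethylpent-4-enoate (acyloxyborane) | C=C(C)[C@@H](C)C(c1ccc(C(=O)OC)o1)C(=O)OB1N(S(=O)(=O)c2cc(C(F)(F)F)cc(C(F)(F)F)c2)[C@@H](c2ccccc2)[C@H](c2ccccc2)N1S(=O)(=O)c1cc(C(F)(F)F)cc(C(F)(F)F)c1 | intermediate (not isolated)
6 | (3S)-2-[5-(methoxycarbonyl)furan-2-yl]-3,4-dimethylpent-4-enoic acid (C2 epimers) | C=C(C)[C@@H](C)C(C(=O)O)c1ccc(C(=O)OC)o1 | intermediate
7 | methyl 5-[(3S)-1-chloro-3,4-dimethyl-1-oxopent-4-en-2-yl]furan-2-carboxylate (C2 epimers) | C=C(C)[C@@H](C)C(C(=O)Cl)c1ccc(C(=O)OC)o1 | intermediate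
8 | oxolane (tetrahydrofuran) | C1CCOC1 | starting material
9 | lithium ethenolate | [Li+].[O-]C=C | intermediate (not isolated)
10 | (ethenyloxy)tri(propan-2-yl)silane | C=CO[Si](C(C)C)(C(C)C)C(C)C | intermediate
11 | (1,2-dibromoethoxy)tri(propan-2-yl)silane | BrCC(Br)O[Si](C(C)C)(C(C)C)C(C)C | intermediate (not isolated)
12 | {[(Z)-2-bromoethenyl]oxy}tri(propan-2-yl)silane | Br/C=C\O[Si](C(C)C)(C(C)C)C(C)C | intermediate
13 | lithium 2-{[tri(propan-2-yl)silyl]oxy}ethynide | [Li+].[C-]#CO[Si](C(C)C)(C(C)C)C(C)C | intermediate (not isolated)
14 | (ethynyloxy)tri(propan-2-yl)silane | C#CO[Si](C(C)C)(C(C)C)C(C)C | intermediate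
15 | methyl 5-[(3R)-3,4-dimethyl-1-oxopenta-1,4-dien-2-yl]furan-2-carboxylate (ketene) | C=C(C)[C@@H](C)C(=C=O)c1ccc(C(=O)OC)o1 | intermediate (not isolated)
16 | methyl 5-{1-[(2R)-3-methylbut-3-en-2-yl]-4-oxo-2-{[tri(propan-2-yl)silyl]oxy}cyclobut-2-en-1-yl}furan-2-carboxylate (ring carbon epimers) | C=C(C)[C@@H](C)C1(c2ccc(C(=O)OC)o2)C(=O)C=C1O[Si](C(C)C)(C(C)C)C(C)C | intermediate (not isolated)
17 | methyl 5-[(3E,5R)-5,6-dimethyl-1-oxo-3-{[tri(propan-2-yl)silyl]oxy}hepta-1,3,6-trien-4-yl]furan-2-carboxylate (dienylketene) | C=C(C)[C@@H](C)/C(c1ccc(C(=O)OC)o1)=C(\O[Si](C(C)C)(C(C)C)C(C)C)C=C=O | intermediate (not isolated)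
18 | methyl 7-[(2R)-3-methylbut-3-en-2-yl]-4-oxo-6-{[tri(propan-2-yl)silyl]oxy}-3a,4-dihydro-1-benzofuran-2-carboxylate (C3a epimers) | C=C(C)[C@@H](C)C1=C2OC(C(=O)OC)=CC2C(=O)C=C1O[Si](C(C)C)(C(C)C)C(C)C | intermediate (not isolated)
19 | methyl 4-hydroxy-7-[(2R)-3-methylbut-3-en-2-yl]-6-{[tri(propan-2-yl)silyl]oxy}-1-benzofuran-2-carboxylate | C=C(C)[C@@H](C)c1c(O[Si](C(C)C)(C(C)C)C(C)C)cc(O)c2cc(C(=O)OC)oc12 | intermediate
20 | methyl 7-[(2R)-3-methylbut-3-en-2-yl]-4,6-bis{[tri(propan-2-yl)silyl]oxy}-1-benzofuran-2-carboxylate | C=C(C)[C@@H](C)c1c(O[Si](C(C)C)(C(C)C)C(C)C)cc(O[Si](C(C)C)(C(C)C)C(C)C)c2cc(C(=O)OC)oc12 | intermediate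
21 | pentane-2,4-dione | CC(=O)CC(C)=O | starting material
22 | 1-bromo-3-methylbut-2-ene | CC(C)=CCBr | starting material
23 | dilithium salt of the 1,3-dianion of pentane-2,4-dione | [Li+].[Li+].[CH2-]C(=O)[CH-]C(C)=O | intermediate (not isolated)
24 | 7-methyloct-6-ene-2,4-dione | CC(=O)CC(=O)CCC=C(C)C | intermediate
25 | dilithium salt of the 1,3-dianion of 7-methyloct-6-ene-2,4-dione | [Li+].[Li+].[CH2-]C(=O)[CH-]C(=O)CCC=C(C)C | intermediate (not isolated)
26 | 2,12-dimethyltrideca-2,11-diene-6,8-dione | CC(C)=CCCC(=O)CC(=O)CCC=C(C)C | intermediate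
27 | dilithium salt of the 5,7-dianion of 2,12-dimethyltrideca-2,11-diene-6,8-dione | [Li+].[Li+].CC(C)=CC[CH-]C(=O)[CH-]C(=O)CCC=C(C)C | intermediate (not isolated)
28 | 9-methyl-2-(3-methylbut-2-en-1-yl)-1-{7-[(2R)-3-methylbut-3-en-2-yl]-4,6-bis{[tri(propan-2-yl)silyl]oxy}-1-benzofuran-2-yl}dec-8-ene-1,3,5-trione (C2 epimers) | C=C(C)[C@@H](C)c1c(O[Si](C(C)C)(C(C)C)C(C)C)cc(O[Si](C(C)C)(C(C)C)C(C)C)c2cc(C(=O)C(CC=C(C)C)C(=O)CC(=O)CCC=C(C)C)oc12 | intermediate
29 | 5-hydroxy-4,6-bis(3-methylbut-2-en-1-yl)-5-{7-[(2R)-3-methylbut-3-en-2-yl]-4,6-bis{[tri(propan-2-yl)silyl]oxy}-1-benzofuran-2-yl}cyclohexane-1,3-dione (ring stereoisomers) | C=C(C)[C@@H](C)c1c(O[Si](C(C)C)(C(C)C)C(C)C)cc(O[Si](C(C)C)(C(C)C)C(C)C)c2cc(C3(O)C(CC=C(C)C)C(=O)CC(=O)C3CC=C(C)C)oc12 | intermediate (not isolated)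
30 | 5-{7-[(2R)-3-methylbut-3-en-2-yl]-4,6-bis{[tri(propan-2-yl)silyl]oxy}-1-benzofuran-2-yl}-4,6-bis(3-methylbut-2-en-1-yl)benzene-1,3-diol | C=C(C)[C@@H](C)c1c(O[Si](C(C)C)(C(C)C)C(C)C)cc(O[Si](C(C)C)(C(C)C)C(C)C)c2cc(-c3c(CC=C(C)C)c(O)cc(O)c3CC=C(C)C)oc12 | intermediate
31 | 2-[3,5-dihydroxy-2,6-bis(3-methylbut-2-en-1-yl)phenyl]-7-[(2R)-3-methylbut-3-en-2-yl]-1-benzofuran-4,6-diol | C=C(C)[C@@H](C)c1c(O)cc(O)c2cc(-c3c(CC=C(C)C)c(O)cc(O)c3CC=C(C)C)oc12 | target

## Step count and risk

Total: 13 steps. Longest linear sequence: 8 steps, from chloride 1 (steps 1, 2, 3, 7, 8, 11, 12, 13); the siloxyalkyne branch from 8 (steps 4, 5, 6, then 7, 8, 11, 12, 13) is equally long. The diketone branch (steps 9 and 10) joins at step 11.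

**Key step (step 7).** The ketene carbon is fully substituted, so the [2+2] addition may be slow and ketene dimerisation may compete. The dienylketene isomer with the branched alkyl group cis to the ketene can suffer a 1,5-hydrogen shift from the stereogenic C–H to the ketene carbon, which would consume material and destroy the stereocentre in that portion. Traces of HCl would hydrate the ynol ether. The fallback forms ring A from an acylketene instead of an ynol ether and sets out from acid chloride 7. Acylation of 2,2-dimethyl-1,3-dioxane-4,6-dione with 7 (pyridine, CH2Cl2, 0 °C) should give methyl 5-[(3S)-1-(2,2-dimethyl-4,6-dioxo-1,3-dioxan-5-yl)-3,4-dimethyl-1-oxopent-4-en-2-yl]furan-2-carboxylate F1. Thermolysis in toluene at 110 °C releases acetone and carbon dioxide, and the enolised acylketene should close on furan C3 to give methyl 4,6-dihydroxy-7-[(2R)-3-methylbut-3-en-2-yl]-1-benzofuran-2-carboxylate F2. Silylation of both hydroxyls (i-Pr3SiCl, imidazole, DMF) rejoins the route at compound 20.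

**Enantioselective rearrangement (step 2).** A mixture of enolate geometries would erode the enantiomeric purity at C3, the second ester carbonyl may tie up the boron reagent and slow enolisation, and the sense of induction is assumed. The fallback separates the enantiomers on a covalent auxiliary and sets out from ester 3. Rearrangement through the silyl ketene acetal (LiN(SiMe3)2, Me3SiCl, THF, −78 °C → rt) should give racemic 2-[5-(methoxycarbonyl)furan-2-yl]-3,4-dimethylpent-4-enoic acid F3. Coupling with lithiated (4S)-4-benzyl-1,3-oxazolidin-2-one through the pivaloyl mixed anhydride gives diastereomeric imides. The (3S) series, methyl 5-{(3S)-1-[(4S)-4-benzyl-2-oxo-1,3-oxazolidin-3-yl]-3,4-dimethyl-1-oxopent-4-en-2-yl}furan-2-carboxylate F4, is separated by chromatography or crystallisation. Cleavage with LiOH/H2O2 at 0 °C returns to acid 6.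

**Ring C closure (step 12).** The triketone may rest as an unreactive polyanion so that closure stalls, alkoxide may fragment the 1,3-dicarbonyl units by retro-Claisen cleavage, closure through oxygen to a 4-pyranone may compete once the medium is acidified, and prolonged exposure to base may shift the isopropenyl double bond into conjugation with ring A and so erase the stereocentre. The fallback attaches ring C preformed and sets out from ester 20.
- Hydrolysis with Me3SnOH (1,2-dichloroethane, 80 °C) should give 7-[(2R)-3-methylbut-3-en-2-yl]-4,6-bis{[tri(propan-2-yl)silyl]oxy}-1-benzofuran-2-carboxylic acid F5.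
- Protodecarboxylation (Ag2CO3 cat., AcOH, DMSO, 120 °C) should give {7-[(2R)-3-methylbut-3-en-2-yl]-1-benzofuran-4,6-diyl}bis(oxy)bis[tri(propan-2-yl)silane] F6.
- Lithiation at C2 (n-BuLi, THF, −78 °C), transmetalation with ZnCl2 and Negishi coupling (Pd2(dba)3, SPhos) with {[5-iodo-4,6-bis(3-methylbut-2-en-1-yl)-1,3-phenylene]bis(oxy)}bis[tri(propan-2-yl)silane] F7 should give the tetrakis(triisopropylsilyl) ether of the target F8. F7 would have to be made separately from a 5-haloresorcinol.
- The conditions of step 13 then lead to the target 31.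

This fallback is longer and brings back a hindered biaryl coupling, which is why it is not the first choice.

**Dianion acylation (step 11).** Proton transfer from the product may quench the secondary carbanion before it has reacted, and the methoxide released may attack the aryl silyl ethers. The fallback changes the acylating agent and sets out from ester 20. Treatment with N,O-dimethylhydroxylamine hydrochloride and i-PrMgCl (THF, −20 °C) should give N-methoxy-N-methyl-7-[(2R)-3-methylbut-3-en-2-yl]-4,6-bis{[tri(propan-2-yl)silyl]oxy}-1-benzofuran-2-carboxamide F9. This reacts with dianion 27 through a stable chelate that releases no alkoxide, and it returns to triketone 28.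

**Carbonylative esterification (step 1).** Zerovalent palladium may ionise the allylic ester product once the chloride is used up, leading to allyl scrambling or C-allylation, and the alcohol may displace the chloride directly to give an ether. The fallback makes the allyl ester with no palladium present and sets out from chloride 1. Hydroxycarbonylation (PdCl2(PPh3)2, CO, H2O, i-Pr2NEt, THF) should give 2-[5-(methoxycarbonyl)furan-2-yl]acetic acid F10. Carbodiimide esterification with alcohol 2 (EDC·HCl, DMAP, CH2Cl2) returns to ester 3.

## Further compounds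

F1 | step 7 | methyl 5-[(3S)-1-(2,2-dimethyl-4,6-dioxo-1,3-dioxan-5-yl)-3,4-dimethyl-1-oxopent-4-en-2-yl]furan-2-carboxylate (C2 epimers) | C=C(C)[C@@H](C)C(c1ccc(C(=O)OC)o1)C(=O)C1C(=O)OC(C)(C)OC1=O
F2 | step 7 | methyl 4,6-dihydroxy-7-[(2R)-3-methylbut-3-en-2-yl]-1-benzofuran-2-carboxylate | C=C(C)[C@@H](C)c1c(O)cc(O)c2cc(C(=O)OC)oc12
F3 | step 2 | racemic 2-[5-(methoxycarbonyl)furan-2-yl]-3,4-dimethylpent-4-enoic acid | C=C(C)C(C)C(C(=O)O)c1ccc(C(=O)OC)o1
F4 | step 2 | methyl 5-{(3S)-1-[(4S)-4-benzyl-2-oxo-1,3-oxazolidin-3-yl]-3,4-dimethyl-1-oxopent-4-en-2-yl}furan-2-carboxylate (C2 epimers) | C=C(C)[C@@H](C)C(C(=O)N1C(=O)OC[C@@H]1Cc1ccccc1)c1ccc(C(=O)OC)o1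
F5 | step 12 | 7-[(2R)-3-methylbut-3-en-2-yl]-4,6-bis{[tri(propan-2-yl)silyl]oxy}-1-benzofuran-2-carboxylic acid | C=C(C)[C@@H](C)c1c(O[Si](C(C)C)(C(C)C)C(C)C)cc(O[Si](C(C)C)(C(C)C)C(C)C)c2cc(C(=O)O)oc12
F6 | step 12 | {7-[(2R)-3-methylbut-3-en-2-yl]-1-benzofuran-4,6-diyl}bis(oxy)bis[tri(propan-2-yl)silane] | C=C(C)[C@@H](C)c1c(O[Si](C(C)C)(C(C)C)C(C)C)cc(O[Si](C(C)C)(C(C)C)C(C)C)c2ccoc12
F7 | step 12 | {[5-iodo-4,6-bis(3-methylbut-2-en-1-yl)-1,3-phenylene]bis(oxy)}bis[tri(propan-2-yl)silane] | Ic1c(CC=C(C)C)c(O[Si](C(C)C)(C(C)C)C(C)C)cc(O[Si](C(C)C)(C(C)C)C(C)C)c1CC=C(C)C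
F8 | step 12 | 2-{2,6-bis(3-methylbut-2-en-1-yl)-3,5-bis{[tri(propan-2-yl)silyl]oxy}phenyl}-7-[(2R)-3-methylbut-3-en-2-yl]-4,6-bis{[tri(propan-2-yl)silyl]oxy}-1-benzofuran | C=C(C)[C@@H](C)c1c(O[Si](C(C)C)(C(C)C)C(C)C)cc(O[Si](C(C)C)(C(C)C)C(C)C)c2cc(-c3c(CC=C(C)C)c(O[Si](C(C)C)(C(C)C)C(C)C)cc(O[Si](C(C)C)(C(C)C)C(C)C)c3CC=C(C)C)oc12
F9 | step 11 | N-methoxy-N-methyl-7-[(2R)-3-methylbut-3-en-2-yl]-4,6-bis{[tri(propan-2-yl)silyl]oxy}-1-benzofuran-2-carboxamide | C=C(C)[C@@H](C)c1c(O[Si](C(C)C)(C(C)C)C(C)C)cc(O[Si](C(C)C)(C(C)C)C(C)C)c2cc(C(=O)N(C)OC)oc12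
F10 | step 1 | 2-[5-(methoxycarbonyl)furan-2-yl]acetic acid | COC(=O)c1ccc(CC(=O)O)o1
A1 | alternative 1 | 2-[3,5-bis(methoxymethoxy)-2,6-bis(3-methylbut-2-en-1-yl)phenyl]-4,6-bis(methoxymethoxy)-7-[(2R)-3-methylbut-3-en-2-yl]-1-benzofuran | C=C(C)[C@@H](C)c1c(OCOC)cc(OCOC)c2cc(-c3c(CC=C(C)C)c(OCOC)cc(OCOC)c3CC=C(C)C)oc12
A2 | alternative 1 | 3-bromo-2-iodo-1,5-bis(methoxymethoxy)-4-[(2R)-3-methylbut-3-en-2-yl]benzene | C=C(C)[C@@H](C)c1c(OCOC)cc(OCOC)c(I)c1Br
A3 | alternative 1 | 1-[3,5-bis(methoxymethoxy)-2,6-bis(3-methylbut-2-en-1-yl)phenyl]ethan-1-one | CC(=O)c1c(CC=C(C)C)c(OCOC)cc(OCOC)c1CC=C(C)C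
A4 | alternative 2 | 2-bromo-5-{4,6-bis[(tert-butyldimethylsilyl)oxy]-7-[(2R)-3-methylbut-3-en-2-yl]-1-benzofuran-2-yl}-4,6-bis(3-methylbut-2-en-1-yl)benzene-1,3-diol | C=C(C)[C@@H](C)c1c(O[Si](C)(C)C(C)(C)C)cc(O[Si](C)(C)C(C)(C)C)c2cc(-c3c(CC=C(C)C)c(O)c(Br)c(O)c3CC=C(C)C)oc12
A5 | alternative 2 | 2-{4-bromo-3,5-bis[(2-methylbut-3-en-2-yl)oxy]phenyl}-4,6-bis[(tert-butyldimethylsilyl)oxy]-7-[(2R)-3-methylbut-3-en-2-yl]-1-benzofuran | C=C(C)[C@@H](C)c1c(O[Si](C)(C)C(C)(C)C)cc(O[Si](C)(C)C(C)(C)C)c2cc(-c3cc(OC(C)(C)C=C)c(Br)c(OC(C)(C)C=C)c3)oc12
A6 | alternative 3 | 2-{3,5-bis[(tert-butyldimethylsilyl)oxy]-2,6-bis(3-methylbut-2-en-1-yl)phenyl}-4,6-bis[(tert-butyldimethylsilyl)oxy]-7-[(2R)-3-methylbut-3-en-2-yl]-1-benzofuran | C=C(C)[C@@H](C)c1c(O[Si](C)(C)C(C)(C)C)cc(O[Si](C)(C)C(C)(C)C)c2cc(-c3c(CC=C(C)C)c(O[Si](C)(C)C(C)(C)C)cc(O[Si](C)(C)C(C)(C)C)c3CC=C(C)C)oc12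
A7 | alternative 3 | ({4,6-bis[(tert-butyldimethylsilyl)oxy]-2-hydroxy-3-[(2R)-3-methylbut-3-en-2-yl]phenyl}methyl)triphenylphosphonium bromide | C=C(C)[C@@H](C)c1c(O)c(C[P+](c2ccccc2)(c2ccccc2)c2ccccc2)c(O[Si](C)(C)C(C)(C)C)cc1O[Si](C)(C)C(C)(C)C.[Br-]
A8 | alternative 3 | 3,5-bis[(tert-butyldimethylsilyl)oxy]-2,6-bis(3-methylbut-2-en-1-yl)benzoyl chloride | O=C(Cl)c1c(CC=C(C)C)c(O[Si](C)(C)C(C)(C)C)cc(O[Si](C)(C)C(C)(C)C)c1CC=C(C)C
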